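**Retrosynthetic overview**
1. Ester C–O bond: β-HIVS ⇒ shikonin + 3-hydroxy-3-methylbutanoic acid. This is the last step and leaves the C-1′–O bond untouched.
2. Shikonin ⇒ its 5,8-bis-MOM, 1′-O-TBS form, so one acid step unmasks all three oxygens.
3. Quinone ring ⇒ Dötz [3+2+1] benzannulation of an aryl(methoxy)carbene–Cr(CO)5 complex, a terminal alkyne and CO. The ring closes by 6π-electrocyclisation of the dienylketene, and Ce(IV) then gives the quinone. This is the only ring built; the benzenoid ring is bought as hydroquinone.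
4. (R)-Propargylic silyl ether ⇒ α-silyloxy ester (DIBAL-H/Ohira–Bestmann) ⇒ methyl (R)-glycidate + isobutenyl Grignard/Cu(I). C-1′ of the target is C-2 of the glycidate.
5. Carbene complex ⇒ hydroquinone (MOM protection, ortho-lithiation, Cr(CO)6, Me3OBF4).

Assumption: 1, 2 (THF solution), 7 and 16 are catalogue items, and 1 is the glycidate enantiomer that derives from L-serine. The target stereocentre is (R), the shikonin series.

**Step 1**
Reactants: 1 methyl (2R)-oxirane-2-carboxylate (methyl (R)-glycidate); 2 2-methylprop-1-en-1-ylmagnesium bromide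
Product: 3 methyl (2R)-2-hydroxy-5-methylhex-4-enoate
Conditions: 2 (1.5 equiv), CuBr·SMe2 (20 mol %), THF, −78 → −40 °C; aq NH4Cl
Reagents that add atoms: none
Why: Copper-catalysed SN2 epoxide opening (organocuprate chemistry) attacks the unhindered C-3 faster than the Grignard attacks the ester at low temperature, so the C-2–O stereocentre bought with 1 is untouched and becomes (R)-C-1′ of the target.

**Step 2**
Reactants: 3 methyl (2R)-2-hydroxy-5-methylhex-4-enoate
Product: 4 methyl (2R)-2-[(tert-butyldimethylsilyl)oxy]-5-methylhex-4-enoate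
Conditions: TBSCl (1.2 equiv), imidazole (2.5 equiv), DMF, rt
Reagents that add atoms: tert-butyldimethylsilyl chloride, CC(C)(C)[Si](C)(C)Cl
Why: Imidazole-promoted O-silylation of a secondary alcohol breaks no bond at the stereocentre, and the resulting ether tolerates hydride, carbonate, chromium and brief Ce(IV).

**Step 3**
Reactants: 4 methyl (2R)-2-[(tert-butyldimethylsilyl)oxy]-5-methylhex-4-enoate
Product: 6 (3R)-3-[(tert-butyldimethylsilyl)oxy]-6-methylhept-5-en-1-yne, via aldehyde 5 (not isolated)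
Conditions: DIBAL-H (1.15 equiv), CH2Cl2, −78 °C; then MeOH, K2CO3 (3 equiv), Ohira–Bestmann reagent (1.5 equiv), −78 °C → rt; Rochelle salt
Reagents that add atoms: dimethyl (1-diazo-2-oxopropyl)phosphonate, CC(=O)C(=[N+]=[N-])P(=O)(OC)OC
Why: DIBAL-H stops at the chelated tetrahedral aluminate, and the released α-silyloxy aldehyde is homologated at once by the Ohira–Bestmann variant of the Seyferth–Gilbert reaction under carbonate conditions too mild to epimerise the α-centre.

**Step 4**
Reactants: 7 hydroquinone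
Product: 8 1,4-bis(methoxymethoxy)benzene
Conditions: NaH (2.4 equiv), MOMCl (2.4 equiv), DMF, 0 °C → rt
Reagents that add atoms: chloromethyl methyl ether, COCCl
Why: Williamson-type O-alkylation of the bis-phenoxide installs two acetal groups that direct lithiation and later leave under mild acid.

**Step 5**
Reactants: 8 1,4-bis(methoxymethoxy)benzene
Product: 11 pentacarbonyl{[2,5-bis(methoxymethoxy)phenyl](methoxy)carbene}chromium(0), via aryllithium 9 (not isolated), via lithium acylchromate 10 (not isolated)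
Conditions: n-BuLi (1.05 equiv), THF, 0 °C; Cr(CO)6 (1.0 equiv), 0 °C → rt; evaporate; Me3OBF4 (1.3 equiv), CH2Cl2, 0 °C → rt
Reagents that add atoms: hexacarbonylchromium, [Cr].[C-]#[O+].[C-]#[O+].[C-]#[O+].[C-]#[O+].[C-]#[O+].[C-]#[O+]; trimethyloxonium tetrafluoroborate, C[O+](C)C.F[B-](F)(F)F; n-butyllithium, [Li]CCCC (lithium of 9 and 10 only)
Why: MOM-directed ortho-metalation, addition of the aryllithium to a CO ligand and O-methylation of the acylate is the classical Fischer carbene synthesis.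

**Step 6**
Reactants: 11 pentacarbonyl{[2,5-bis(methoxymethoxy)phenyl](methoxy)carbene}chromium(0); 6 (3R)-3-[(tert-butyldimethylsilyl)oxy]-6-methylhept-5-en-1-yne
Product: 14 2-{(1R)-1-[(tert-butyldimethylsilyl)oxy]-4-methylpent-3-en-1-yl}-5,8-bis(methoxymethoxy)naphthalene-1,4-dione, via dienylketene complex 12 (not isolated), via naphthol complex 13 (not isolated)
Conditions: 11 (1.3 equiv), 6 (1.0 equiv), degassed THF (0.1 M), 55 °C, 16 h; then CAN (7 equiv), MeCN–H2O, 0 °C, 20 min
Reagents that add atoms: water, O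
Why: In the Dötz [3+2+1] benzannulation, CO loss followed by alkyne and CO insertion gives 12, whose 6π-electrocyclisation onto the free ortho carbon closes the new ring and tautomerises to 13; Ce(IV) then strips chromium and oxidatively demethylates the p-methoxynaphthol, either alkyne orientation converges on the same quinone, and the propargylic stereocentre is a spectator.

**Step 7**
Reactants: 14 2-{(1R)-1-[(tert-butyldimethylsilyl)oxy]-4-methylpent-3-en-1-yl}-5,8-bis(methoxymethoxy)naphthalene-1,4-dione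
Product: 15 shikonin, 5,8-dihydroxy-2-[(1R)-1-hydroxy-4-methylpent-3-en-1-yl]naphthalene-1,4-dione
Conditions: 3 M aq HCl–THF (1:3), 25 °C, Ar, dark
Reagents that add atoms: none
Why: Acid-catalysed acetal and silyl ether hydrolysis removes the two phenolic MOM groups (activated by the peri carbonyls) and the secondary TBS ether by O–CH2 and O–Si cleavage only, so the C-1′–O bond and its (R) configuration are kept.

**Step 8**
Reactants: 15 shikonin; 16 3-hydroxy-3-methylbutanoic acid
Product: 17 β-HIVS, (1R)-1-(5,8-dihydroxy-1,4-dioxo-1,4-dihydronaphthalen-2-yl)-4-methylpent-3-en-1-yl 3-hydroxy-3-methylbutanoate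
Conditions: 16 (1.5 equiv), DCC (1.5 equiv), DMAP (0.2 equiv), CH2Cl2, 0 °C → rt, dark
Reagents that add atoms: none
Why: Steglich esterification acylates only the secondary side-chain OH, because the peri-phenols are locked in hydrogen bonds and the tertiary OH of 16 is too hindered, and acyl transfer to oxygen retains the (R) centre.

**Compound list**
1 | methyl (2R)-oxirane-2-carboxylate | COC(=O)[C@H]1CO1 | starting material
2 | 2-methylprop-1-en-1-ylmagnesium bromide | CC(C)=C[Mg]Br | starting material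
3 | methyl (2R)-2-hydroxy-5-methylhex-4-enoate | CC(C)=CC[C@@H](O)C(=O)OC | intermediate
4 | methyl (2R)-2-[(tert-butyldimethylsilyl)oxy]-5-methylhex-4-enoate | CC(C)=CC[C@@H](O[Si](C)(C)C(C)(C)C)C(=O)OC | intermediate
5 | (2R)-2-[(tert-butyldimethylsilyl)oxy]-5-methylhex-4-enal | CC(C)=CC[C@@H](O[Si](C)(C)C(C)(C)C)C=O | intermediate
6 | (3R)-3-[(tert-butyldimethylsilyl)oxy]-6-methylhept-5-en-1-yne | CC(C)=CC[C@@H](O[Si](C)(C)C(C)(C)C)C#C | intermediate
7 | hydroquinone | Oc1ccc(O)cc1 | starting material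
8 | 1,4-bis(methoxymethoxy)benzene | COCOc1ccc(OCOC)cc1 | intermediate
9 | 2,5-bis(methoxymethoxy)phenyllithium | [Li]c1cc(OCOC)ccc1OCOC | intermediate
10 | lithium pentacarbonyl[2,5-bis(methoxymethoxy)benzoyl]chromate | [Li+].[O-]C(=[Cr])c1cc(OCOC)ccc1OCOC.[C-]#[O+].[C-]#[O+].[C-]#[O+].[C-]#[O+].[C-]#[O+] | intermediate
11 | pentacarbonyl{[2,5-bis(methoxymethoxy)phenyl](methoxy)carbene}chromium(0) | COC(=[Cr])c1cc(OCOC)ccc1OCOC.[C-]#[O+].[C-]#[O+].[C-]#[O+].[C-]#[O+].[C-]#[O+] | intermediate
12 | tricarbonylchromium complex of the (R)-dienylketene O=C=C(side chain)–CH=C(OMe)Ar, aryl cis to the ketene carbon | CC(C)=CC[C@@H](O[Si](C)(C)C(C)(C)C)C(=C=O)/C=C(/OC)c1cc(OCOC)ccc1OCOC.[Cr].[C-]#[O+].[C-]#[O+].[C-]#[O+] | intermediate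
13 | tricarbonylchromium complex of 2-{(1R)-1-[(tert-butyldimethylsilyl)oxy]-4-methylpent-3-en-1-yl}-4-methoxy-5,8-bis(methoxymethoxy)naphthalen-1-ol | CC(C)=CC[C@@H](O[Si](C)(C)C(C)(C)C)c1cc(OC)c2c(OCOC)ccc(OCOC)c2c1O.[Cr].[C-]#[O+].[C-]#[O+].[C-]#[O+] | intermediate
14 | 2-{(1R)-1-[(tert-butyldimethylsilyl)oxy]-4-methylpent-3-en-1-yl}-5,8-bis(methoxymethoxy)naphthalene-1,4-dione | CC(C)=CC[C@@H](O[Si](C)(C)C(C)(C)C)C1=CC(=O)c2c(OCOC)ccc(OCOC)c2C1=O | intermediate
15 | shikonin | CC(C)=CC[C@@H](O)C1=CC(=O)c2c(O)ccc(O)c2C1=O | intermediate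
16 | 3-hydroxy-3-methylbutanoic acid | CC(C)(O)CC(=O)O | starting material
17 | β-HIVS | CC(C)=CC[C@@H](OC(=O)CC(C)(C)O)C1=CC(=O)c2c(O)ccc(O)c2C1=O | target

**Total step count:** 8. **Longest linear sequence:** 6 (steps 1, 2, 3, 6, 7, 8 from 1).

**Three steps most likely to fail**

**Step 6 (benzannulation/Ce(IV)).** The chelating MOM oxygens may divert the vinylcarbene to indene or cyclobutenone products, and the acetals may not survive acidic Ce(IV).
- The fallback sets out from 6 and comes back at 17. It masks the peri-oxygens as methyl ethers and unmasks them oxidatively at the very end.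
- Commercial 2-bromo-1,4-dimethoxybenzene is treated with n-BuLi, Cr(CO)6 and Me3OBF4. The reaction passes through 2,5-dimethoxyphenyllithium F1 and lithium pentacarbonyl(2,5-dimethoxybenzoyl)chromate F2 to give pentacarbonyl[(2,5-dimethoxyphenyl)(methoxy)carbene]chromium F3.
- Benzannulation of F3 with 6 runs through the dimethoxy dienylketene complex F4 and the trimethoxy naphthol complex F5. CAN then gives the O-TBS 5,8-dimethoxynaphthoquinone F6.
- HF·pyridine frees 5,8-di-O-methylshikonin F7, and Steglich coupling with 16 gives 5,8-di-O-methyl-β-HIVS F8.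
- AgO/6 M HNO3 in acetone (rt, minutes) oxidatively demethylates the dimethoxy ring to the naphthalene-1,4,5,8-tetraone ester F9. An aqueous Na2S2O4 wash reduces F9 to 17.

**Step 7 (global acid unmasking).** Free shikonin in acid can close to cycloshikonin through its C-1′ OH and the prenyl alkene, or can ionise at C-1′ and lose ee.
- The fallback sets out from 14 and comes back at 17. It reorders the endgame so that no free C-1′ OH ever meets acid.
- Buffered HF·pyridine in THF removes only the silyl group to give 5,8-bis-O-(methoxymethyl)shikonin F10.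
- DCC/DMAP with 16 gives 5,8-bis-O-(methoxymethyl)-β-HIVS F11.
- The phenolic acetals are then taken off heterogeneously with NaHSO4·SiO2 in CH2Cl2 at rt to give 17.

**Step 8 (Steglich with an unprotected β-hydroxy acid).** Activated 16 can self-condense, close to the β-lactone or rearrange to the N-acylurea while sensitive 15 waits.
- The fallback sets out from 16 (coupled with 15) and comes back at 17. It uses a protected acid.
- TESOTf/2,6-lutidine converts 16 into triethylsilyl 3-methyl-3-(triethylsilyloxy)butanoate F12.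
- K2CO3 in aqueous MeOH at 0 °C cleaves only the silyl ester to give 3-methyl-3-(triethylsilyloxy)butanoic acid F13.
- DCC/DMAP with 15 gives shikonin 3-methyl-3-(triethylsilyloxy)butanoate F14, and HF·pyridine in THF at 0 °C releases 17.

**Further compounds**
F1 | step 6 | 2,5-dimethoxyphenyllithium | [Li]c1cc(OC)ccc1OC
F2 | step 6 | lithium pentacarbonyl(2,5-dimethoxybenzoyl)chromate | [Li+].[O-]C(=[Cr])c1cc(OC)ccc1OC.[C-]#[O+].[C-]#[O+].[C-]#[O+].[C-]#[O+].[C-]#[O+]
F3 | step 6 | pentacarbonyl[(2,5-dimethoxyphenyl)(methoxy)carbene]chromium | COC(=[Cr])c1cc(OC)ccc1OC.[C-]#[O+].[C-]#[O+].[C-]#[O+].[C-]#[O+].[C-]#[O+]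
F4 | step 6 | dimethoxy dienylketene complex | CC(C)=CC[C@@H](O[Si](C)(C)C(C)(C)C)C(=C=O)/C=C(/OC)c1cc(OC)ccc1OC.[Cr].[C-]#[O+].[C-]#[O+].[C-]#[O+]
F5 | step 6 | trimethoxy naphthol complex | CC(C)=CC[C@@H](O[Si](C)(C)C(C)(C)C)c1cc(OC)c2c(OC)ccc(OC)c2c1O.[Cr].[C-]#[O+].[C-]#[O+].[C-]#[O+]
F6 | step 6 | O-TBS 5,8-dimethoxynaphthoquinone | CC(C)=CC[C@@H](O[Si](C)(C)C(C)(C)C)C1=CC(=O)c2c(OC)ccc(OC)c2C1=O
F7 | step 6 | 5,8-di-O-methylshikonin | CC(C)=CC[C@@H](O)C1=CC(=O)c2c(OC)ccc(OC)c2C1=O
F8 | step 6 | 5,8-di-O-methyl-β-HIVS | CC(C)=CC[C@@H](OC(=O)CC(C)(C)O)C1=CC(=O)c2c(OC)ccc(OC)c2C1=O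
F9 | step 6 | naphthalene-1,4,5,8-tetraone ester | CC(C)=CC[C@@H](OC(=O)CC(C)(C)O)C1=CC(=O)C2=C(C1=O)C(=O)C=CC2=O
F10 | step 7 | 5,8-bis-O-(methoxymethyl)shikonin | CC(C)=CC[C@@H](O)C1=CC(=O)c2c(OCOC)ccc(OCOC)c2C1=O
F11 | step 7 | 5,8-bis-O-(methoxymethyl)-β-HIVS | CC(C)=CC[C@@H](OC(=O)CC(C)(C)O)C1=CC(=O)c2c(OCOC)ccc(OCOC)c2C1=O
F12 | step 8 | triethylsilyl 3-methyl-3-(triethylsilyloxy)butanoate | CC[Si](CC)(CC)OC(=O)CC(C)(C)O[Si](CC)(CC)CC
F13 | step 8 | 3-methyl-3-(triethylsilyloxy)butanoic acid | CC[Si](CC)(CC)OC(C)(C)CC(=O)O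
F14 | step 8 | shikonin 3-methyl-3-(triethylsilyloxy)butanoate | CC(C)=CC[C@@H](OC(=O)CC(C)(C)O[Si](CC)(CC)CC)C1=CC(=O)c2c(O)ccc(O)c2C1=O
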